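**Even count.** An easy count came first: the catalyst has four forms, so with no preference each holds a quarter, and the question is which form beats that mark.

substrate 0.71 M; gas 200 mM (held); free catalyst 2.5 mol%

    reagent + free catalyst → catalyst intermediate A (k1 = 39.4 /M/min)
    substrate + catalyst intermediate A → catalyst intermediate B (k2 = 2.46 /M/min)
    catalyst intermediate B → free catalyst + target (k3 = 6.03 /min)
    gas ⇌ reagent, rate k4*(csat - [reagent]) (k4 = 0.0654 /min, csat = 200 mM)
    free catalyst ⇌ dormant form (K5 = 8.12, k5 = 0.0635 /min)

- the form that holds most of the catalyst when 50% of the substrate are converted (dormant form / catalyst intermediate A / free catalyst / catalyst intermediate B)
- its share of the catalyst then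

**Time shares.** At half conversion c(substrate) is 0.355 M. I gave each form a share in proportion to the time the catalyst spends in it per turnover, and I took the dormant form as balanced with free catalyst. Free catalyst waits one over the first rate constant times c(reagent), catalyst intermediate A waits 1.15 min, catalyst intermediate B waits 0.166 min, and the dormant form counts the equilibrium constant times free catalyst's wait. Dormant form and catalyst intermediate A tie at the tipping level, the c(reagent) equal to that equilibrium constant times the second step's rate constant times c(substrate), over the first rate constant: 0.180 M.

**Two extremes.** In the full version I let c(reagent) stand at saturation. One turnover then took 2.47 min of catalyst time, and my count gave the dormant form 41.7%, less than catalyst intermediate A's 46.4%. But at that pace 17.7 mM of catalyst turns over 7.19 mM/min, and the gas delivers that only at a deficit, which in my reckoning leaves c(reagent) at 90.0 mM. In this drawn-down version my count gave the dormant form 59.0%. Its slower turnover needs a smaller deficit, which in the reckoning puts c(reagent) at 130 mM, below the tipping level. There my count gave a dormant share of 51.3%. Setting aside the filling of the solution, I committed to the dormant form at about 55.1%.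

**The forecast.** It named the same form, the dormant form, at 50%, where my figure was 55.1%: “Dormant holds the most, at about 50%, though A is close.”

**The simulation.** Half conversion came at 0.876 h, with the dormant form holding 54.0%. Catalyst intermediate A, the resting state of the working round, held 33.8%.

**The crossing.** At 1.00 h the tipping level was 0.161 M and c(reagent) lay below it at 0.111 M, with the dormant form at 54.0% against 35.1% for catalyst intermediate A. At 2.00 h the level had sunk to 0.0533 M, c(reagent) stood above it at 0.154 M, and catalyst intermediate A led with 50.4% against 45.3%, though the dormant form, at 20.7 times free catalyst, was by then above the balance of 8.12 that the level assumes. Catalyst parked in the dormant form cost this flask rate: a simulated run without the exchange between free catalyst and dormant form reached 1.77 times the actual rate at half conversion.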